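Ring B of the target carries the ether oxygen on C1', OH on C2' and bromine on C3', C4' and C6'; it is treated as a 2,4,6-tribromophenyl ether whose C2' bromine has shifted to C3' and handed its place to oxygen. One operation achieves this: LiN(iPr)2 sets off a halogen dance and the resulting C2' aryllithium is borylated and oxidised, which creates the C3'–Br and C2'–O bonds together. The substrate is 6-(2,4,6-tribromophenoxy)-1,4-dioxaspiro[4.5]decane, in which ring A is still a ketal-masked cyclohexanone; afterwards that ring is aromatised by bromination–dehydrobromination, brominated once more and O-methylated.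

Key step: step 3

Assumption: ring A is numbered C1 (diaryl ether oxygen), C2 (OMe), C3 and C5 (Br); ring B is numbered C1' (ether oxygen), C2' (OH), C3', C4', C6' (Br), C5' (H). The target is achiral, and every intermediate with a cyclohexane stereocentre is used as the racemate.

Step 1
Reactants: 1 2,4,6-tribromophenol; 2 2-chlorocyclohexanone
Product: 3 2-(2,4,6-tribromophenoxy)cyclohexan-1-one (racemic)
Conditions: K2CO3, KI (cat.), DMF, 60 °C
Reagents that add atoms: none
Why: Williamson ether synthesis, in which the phenoxide displaces chloride (iodide after in-situ Finkelstein exchange) from the carbonyl-activated α-carbon by SN2, K2CO3 being too weak a base to divert the chloroketone into Favorskii rearrangement; the new stereocentre forms as a racemate and is destroyed later on aromatisation.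

Step 2
Reactants: 3 2-(2,4,6-tribromophenoxy)cyclohexan-1-one; 4 ethylene glycol
Product: 5 6-(2,4,6-tribromophenoxy)-1,4-dioxaspiro[4.5]decane (racemic)
Conditions: TsOH·H2O (cat.), toluene, reflux, water separator
Reagents that add atoms: none
Why: Acid-catalysed ketalisation driven by azeotropic removal of water masks the ketone and so removes the only acidic C–H bonds outside ring B before the amide base is used; the existing stereocentre stays racemic.

Step 3
Reactants: 5 6-(2,4,6-tribromophenoxy)-1,4-dioxaspiro[4.5]decane
Product: 10 2,3,5-tribromo-6-(1,4-dioxaspiro[4.5]decan-6-yloxy)phenol (racemic), via kinetic aryllithium 6 (not isolated), via tetrabromo ether 7 (not isolated), via rearranged aryllithium 8 (not isolated), via arylboronate 9 (not isolated)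
Conditions: LiN(iPr)2 (1.05 equiv, added dropwise), THF, −78 °C; B(OMe)3, −78 → 0 °C; AcOH, 30% H2O2 (aq), 0 °C → rt
Reagents that add atoms: hydrogen peroxide, OO
Why: LiN(iPr)2 removes the ring proton at C3' (equivalent to C5'), the only acidic C–H because it lies between two bromines, to give 6; 6 abstracts bromine from C2' of a second arene so that a trace of 7 arises, and 6 then exchanges with the C2' bromine of 7 to deliver 8 while regenerating 7, the net result being a 1,2-shift of bromine from C2' to C3'. B(OMe)3 captures 8 as 9, whose aryl group migrates from boron to oxygen on treatment with H2O2, so the C2'–O bond forms exactly where lithium sat. The closest known reaction type is the base-induced halogen dance of oligobromoarenes bearing an ortho-directing oxygen substituent with electrophilic trapping of the rearranged aryllithium, and borylation–oxidation of doubly ortho-substituted aryllithiums is routine. No ring is closed and no stereocentre is created, the ketal stereocentre being a spectator. The step needs positional selectivity for lithium at C2', which is a thermodynamic choice: 8 gains an ortho ether oxygen that stabilises the carbanion inductively and, together with a ketal oxygen, chelates lithium, while one ortho bromine is kept; dropwise base addition keeps 5 present as bromine donor, one equivalent of base avoids a second metalation at C5', and −78 °C suppresses loss of LiBr to an aryne. The ketal ring has no acidic C–H, so metalation is confined to ring B.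

Step 4
Reactants: 10 2,3,5-tribromo-6-(1,4-dioxaspiro[4.5]decan-6-yloxy)phenol
Product: 12 2,3,5-tribromo-6-[(2-oxocyclohexyl)oxy]phenyl 4-methylbenzenesulfonate (racemic), via tosylate ketal 11 (not isolated)
Conditions: TsCl, Et3N, DMAP (cat.), THF, rt; then 3 M HCl (aq), 55 °C
Reagents that add atoms: 4-methylbenzenesulfonyl chloride, Cc1ccc(cc1)S(Cl)(=O)=O; water, O
Why: Sulfonylation of the acidic ring B phenol (nucleophilic catalysis by DMAP) is followed in the same flask by acid-catalysed ketal hydrolysis, to which the aryl sulfonate, the alkyl aryl ether and the aryl bromides are inert; the tosylate deactivates ring B towards bromine and keeps its oxygen out of the later methylation.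

Step 5
Reactants: 12 2,3,5-tribromo-6-[(2-oxocyclohexyl)oxy]phenyl 4-methylbenzenesulfonate
Product: 14 2,3,5-tribromo-6-(3-bromo-2-hydroxyphenoxy)phenyl 4-methylbenzenesulfonate, via tribromoketone 13 (not isolated)
Conditions: Br2 (3.1 equiv), AcOH, 50 °C; evaporate; Li2CO3, LiBr, DMF, 100 °C
Reagents that add atoms: bromine, BrBr
Why: Acid-catalysed α-bromination replaces all three α-hydrogens of the ketone, and LiBr/Li2CO3 then effects twofold dehydrobromination (the classical halogenation–dehydrohalogenation aromatisation of a cyclohexanone) to a dienone that tautomerises to the phenol, the surviving α-bromine ending up ortho to the new OH at C3 of ring A; ring B, with three bromines and a sulfonate, does not react with Br2.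

Step 6
Reactants: 14 2,3,5-tribromo-6-(3-bromo-2-hydroxyphenoxy)phenyl 4-methylbenzenesulfonate
Product: 15 2,3,5-tribromo-6-(3,5-dibromo-2-hydroxyphenoxy)phenyl 4-methylbenzenesulfonate
Conditions: Br2 (1.1 equiv), AcOH, rt
Reagents that add atoms: bromine, BrBr
Why: Electrophilic aromatic bromination, in which the free OH on C2 of ring A directs to its only open activated position, the para carbon C5, while the electron-poor sulfonylated ring B is inert.

Step 7
Reactants: 15 2,3,5-tribromo-6-(3,5-dibromo-2-hydroxyphenoxy)phenyl 4-methylbenzenesulfonate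
Product: 16 2,3,5-tribromo-6-(3,5-dibromo-2-methoxyphenoxy)phenyl 4-methylbenzenesulfonate
Conditions: MeI, K2CO3, acetone, reflux
Reagents that add atoms: iodomethane, CI
Why: Williamson O-methylation of the single free phenol (as its potassium phenoxide) by SN2 on iodomethane, the ring B oxygen being blocked as the sulfonate.

Step 8
Reactants: 16 2,3,5-tribromo-6-(3,5-dibromo-2-methoxyphenoxy)phenyl 4-methylbenzenesulfonate
Product: 17 2,3,5-tribromo-6-(3,5-dibromo-2-methoxyphenoxy)phenol (target)
Conditions: KOH, 1,4-dioxane/H2O, 80 °C; then HCl (aq)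
Reagents that add atoms: none
Why: Saponification of the aryl sulfonate by hydroxide attack at sulfur is made easy by the good leaving ability of the tribrominated phenoxide; the alcohol-free medium avoids formation of a methylating sulfonate ester, and the aryl bromides, the methyl ether and the diaryl ether are stable to aqueous base at this temperature.

Compound list
1 | 2,4,6-tribromophenol | Oc1c(Br)cc(Br)cc1Br | starting material
2 | 2-chlorocyclohexanone (racemic) | O=C1CCCCC1Cl | starting material
3 | 2-(2,4,6-tribromophenoxy)cyclohexan-1-one (racemic) | O=C1CCCCC1Oc1c(Br)cc(Br)cc1Br | intermediate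
4 | ethylene glycol | OCCO | starting material
5 | 6-(2,4,6-tribromophenoxy)-1,4-dioxaspiro[4.5]decane (racemic) | Brc1cc(Br)c(OC2CCCCC23OCCO3)c(Br)c1 | intermediate
6 | [2,4,6-tribromo-3-(1,4-dioxaspiro[4.5]decan-6-yloxy)phenyl]lithium (racemic; lithium at C3' between two bromines) | [Li]c1c(Br)cc(Br)c(OC2CCCCC23OCCO3)c1Br | intermediate
7 | 6-(2,3,4,6-tetrabromophenoxy)-1,4-dioxaspiro[4.5]decane (racemic; bromine carrier) | Brc1cc(Br)c(OC2CCCCC23OCCO3)c(Br)c1Br | intermediate
8 | [2,3,5-tribromo-6-(1,4-dioxaspiro[4.5]decan-6-yloxy)phenyl]lithium (racemic; lithium at C2') | [Li]c1c(Br)c(Br)cc(Br)c1OC1CCCCC12OCCO2 | intermediate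
9 | dimethyl [2,3,5-tribromo-6-(1,4-dioxaspiro[4.5]decan-6-yloxy)phenyl]boronate (racemic) | COB(OC)c1c(Br)c(Br)cc(Br)c1OC1CCCCC12OCCO2 | intermediate
10 | 2,3,5-tribromo-6-(1,4-dioxaspiro[4.5]decan-6-yloxy)phenol (racemic) | Oc1c(Br)c(Br)cc(Br)c1OC1CCCCC12OCCO2 | intermediate
11 | 2,3,5-tribromo-6-(1,4-dioxaspiro[4.5]decan-6-yloxy)phenyl 4-methylbenzenesulfonate (racemic) | Cc1ccc(cc1)S(=O)(=O)Oc1c(Br)c(Br)cc(Br)c1OC1CCCCC12OCCO2 | intermediate
12 | 2,3,5-tribromo-6-[(2-oxocyclohexyl)oxy]phenyl 4-methylbenzenesulfonate (racemic) | Cc1ccc(cc1)S(=O)(=O)Oc1c(Br)c(Br)cc(Br)c1OC1CCCCC1=O | intermediate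
13 | 2,3,5-tribromo-6-[(1,3,3-tribromo-2-oxocyclohexyl)oxy]phenyl 4-methylbenzenesulfonate (racemic) | Cc1ccc(cc1)S(=O)(=O)Oc1c(Br)c(Br)cc(Br)c1OC1(Br)CCCC(Br)(Br)C1=O | intermediate
14 | 2,3,5-tribromo-6-(3-bromo-2-hydroxyphenoxy)phenyl 4-methylbenzenesulfonate | Cc1ccc(cc1)S(=O)(=O)Oc1c(Br)c(Br)cc(Br)c1Oc1cccc(Br)c1O | intermediate
15 | 2,3,5-tribromo-6-(3,5-dibromo-2-hydroxyphenoxy)phenyl 4-methylbenzenesulfonate | Cc1ccc(cc1)S(=O)(=O)Oc1c(Br)c(Br)cc(Br)c1Oc1cc(Br)cc(Br)c1O | intermediate
16 | 2,3,5-tribromo-6-(3,5-dibromo-2-methoxyphenoxy)phenyl 4-methylbenzenesulfonate | COc1c(Br)cc(Br)cc1Oc1c(Br)cc(Br)c(Br)c1OS(=O)(=O)c1ccc(C)cc1 | intermediate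
17 | 2,3,5-tribromo-6-(3,5-dibromo-2-methoxyphenoxy)phenol | COc1c(Br)cc(Br)cc1Oc1c(Br)cc(Br)c(Br)c1O | target

Total step count: 8. Longest linear sequence: 8 steps (1 → 3 → 5 → 10 → 12 → 14 → 15 → 16 → 17).

Steps most likely to fail

Step 3. The bromine migration may stall or end at the wrong isomer. The first aryllithium between two bromines may simply persist, lithium may drift to C5' by amine-mediated proton transfer, or LiBr may be lost to an aryne. Oxygen would then be placed on the wrong carbon or the material would oligomerise. The fallback uses only electrophilic substitution and no aryllithium; it sets out from 2 together with purchased 2-bromo-6-methoxyphenol (COc1cccc(Br)c1O) and returns to the route at 12. The phenol is tosylated (TsCl, Et3N, DMAP, CH2Cl2) to 2-bromo-6-methoxyphenyl 4-methylbenzenesulfonate F1. BBr3 (CH2Cl2, −78 → 0 °C) should cleave the methyl ether and spare the sulfonate, giving 2-bromo-6-hydroxyphenyl 4-methylbenzenesulfonate F2. Br2 (2.1 equiv, AcOH) should enter ortho and para to the free OH to give 2,3,5-tribromo-6-hydroxyphenyl 4-methylbenzenesulfonate F3, which already holds the full ring B pattern. Alkylation of F3 with 2 (K2CO3, KI, DMF, 60 °C), as in step 1, would give 12, and steps 5 to 8 follow unchanged.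

Step 5. Bromination at the hindered α-carbon that bears the aryloxy group may stay incomplete, leaving a geminal dibromide that cannot aromatise. In hot DMF the ring A phenoxide may also take over the sulfonyl group from the ring B oxygen, which would destroy the differentiation of the two phenols. The fallback sets out from 12 and returns at 15. Oxidative dehydrogenation with I2 (cat.) in DMSO at 100 °C (iodine-catalysed aromatisation of a 2-substituted cyclohexanone with DMSO as terminal oxidant, no phenoxide being formed) should give 2,3,5-tribromo-6-(2-hydroxyphenoxy)phenyl 4-methylbenzenesulfonate F4. Br2 (2.1 equiv, AcOH, rt) should then brominate ortho and para to the ring A hydroxyl and give 15 directly.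

Step 1. The SN2 displacement by a hindered, weakly nucleophilic phenoxide at a secondary carbon may be slow, so that base-induced self-condensation or elimination of the chloroketone competes. The fallback sets out from 1 and returns at 3. Base-catalysed ring opening of purchased cyclohexene oxide (C1CCC2OC2C1) by the phenoxide (K2CO3, DMF, 110 °C) should give, by anti opening, trans-2-(2,4,6-tribromophenoxy)cyclohexan-1-ol F5 as the racemate. Swern oxidation ((COCl)2, DMSO, Et3N, CH2Cl2, −78 °C) then gives 3.

Further compounds
F1 | step 3 | 2-bromo-6-methoxyphenyl 4-methylbenzenesulfonate | COc1cccc(Br)c1OS(=O)(=O)c1ccc(C)cc1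
F2 | step 3 | 2-bromo-6-hydroxyphenyl 4-methylbenzenesulfonate | Oc1cccc(Br)c1OS(=O)(=O)c1ccc(C)cc1
F3 | step 3 | 2,3,5-tribromo-6-hydroxyphenyl 4-methylbenzenesulfonate | Oc1c(Br)cc(Br)c(Br)c1OS(=O)(=O)c1ccc(C)cc1
F4 | step 5 | 2,3,5-tribromo-6-(2-hydroxyphenoxy)phenyl 4-methylbenzenesulfonate | Cc1ccc(cc1)S(=O)(=O)Oc1c(Br)c(Br)cc(Br)c1Oc1ccccc1O
F5 | step 1 | trans-2-(2,4,6-tribromophenoxy)cyclohexan-1-ol (racemic; the (1R,2R) enantiomer is drawn) | O[C@@H]1CCCC[C@H]1Oc1c(Br)cc(Br)cc1Br
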